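**Target:** methyl {(3R,5S)-3,5-dimethyl-5-[(7E,9E,12Z)-pentadeca-7,9,12-trien-1-yl]-1,2-dioxolan-3-yl}acetate. The CH2CO2Me arm on C3 and the side chain on C5 are trans.

**Retrosynthetic overview**
1. Side chain last: C9=C10 by Julia–Kocienski olefination, C7=C8 by Wittig homologation of a C7 aldehyde, the saturated stretch by cross-metathesis/diimide on a C5 allyl group; the C3 acetate arm by glycol cleavage of a CH2CH(OH)CH2OPMB arm.
2. C5 (quaternary): allylsilane opening, with inversion, of a bridged peroxyketal (a 2,6,7-trioxabicyclo[3.2.1]octane) whose temporary oxane ring ties the arm oxygen to C5 and is cleaved in that step.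
3. 1,2-Dioxolane: grown from a cyclopropanol by insertion of O2 into its C1–C2 bond (three ring atoms to five); the oxane bridge closes in the same operation. Ring order: cyclopropane, then dioxolane plus temporary oxane, then oxane opened.
4. Enabling feature: ring atoms C3–C4–C5 are a carbon triad in which C5 (Me, O) is a masked methyl ketone β to the fully substituted peroxide carbon C3 (Me, arm). This is the retron of a 1,2-dimethyl-2-alkylcyclopropan-1-ol (carbinol C to C5, quaternary C to C3, ring CH2 to C4), and the arm oxygen can reach C5 through a six-membered ring.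
5. Cyclopropanol from Simmons–Smith reaction of a silyl enol ether; its ketone comes from ethyl 2-methylacetoacetate and (R)-PMB glycidyl ether. The glycidyl carbinol carbon is the only source of chirality: it turns the two C3 epimers into separable diastereomers and is later excised.

Key step: step 5

Remark: (R)-glycidyl 4-methoxybenzyl ether is treated as a purchasable building block; it is otherwise one Williamson etherification away from (S)-glycidol.

**Route**

Step 1
Reactants: 1 ethyl 2-methyl-3-oxobutanoate; 2 (2R)-2-{[(4-methoxyphenyl)methoxy]methyl}oxirane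
Product: 3 (5R)-3-acetyl-5-{[(4-methoxyphenyl)methoxy]methyl}-3-methyloxolan-2-one (C3 epimers)
Conditions: NaOEt (0.2 equiv), EtOH, 50 °C
Reagents that add atoms: none
Why: Acetoacetic ester alkylation: the enolate of 1 should open the epoxide at its CH2 terminus (SN2, the carbinol centre of 2 is untouched and becomes C5 of the lactone) and the alkoxide lactonises onto the ethyl ester; ethoxide is kept catalytic to suppress retro-Claisen deacetylation, and the new quaternary centre forms as both epimers without consequence because it later becomes sp2.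

Step 2
Reactants: 3
Product: 5 (5R)-5-hydroxy-6-[(4-methoxyphenyl)methoxy]-3-methylhexan-2-one (C3 epimers), via keto acid 4 (not isolated)
Conditions: LiOH, THF/H2O, 0 °C; then 1 M HCl to pH 4, 50 °C
Reagents that add atoms: none
Why: Saponification of the lactone followed by decarboxylation of the β-keto acid (ketonic cleavage of an acetoacetic ester) should leave the γ-hydroxy ketone, which also exists as its cyclic hemiketal; the carbinol centre is untouched.

Step 3
Reactants: 5
Product: 6 {[(5R)-6-[(4-methoxyphenyl)methoxy]-3-methyl-5-[(trimethylsilyl)oxy]hex-2-en-2-yl]oxy}(trimethyl)silane (E/Z mixture)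
Conditions: TMSCl, Et3N, DMF, rt then 90 °C
Reagents that add atoms: chlorotrimethylsilane, C[Si](C)(C)Cl
Why: Silyl enol ether formation under equilibrating (House) conditions should favour the tetrasubstituted enol ether and caps the secondary hydroxyl first, which stops hemiketal formation; enol geometry is irrelevant, and any terminal regioisomer is carried forward and removed after step 5.

Step 4
Reactants: 6
Product: 8 2-{(2R)-2-hydroxy-3-[(4-methoxyphenyl)methoxy]propyl}-1,2-dimethylcyclopropan-1-ol (ring diastereomers), via bis-silyl cyclopropane 7 (not isolated)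
Conditions: Et2Zn, CH2I2, CH2Cl2, 0 °C to rt; then K2CO3 (cat.), MeOH, 0 °C
Reagents that add atoms: diiodomethane, ICI
Why: Simmons–Smith cyclopropanation (Furukawa variant) of the electron-rich enol ether followed by mild methanolysis of both silyl ethers should give the tertiary cyclopropanol; the two ring stereocentres form without control, which is acceptable because both are erased in step 5.

Step 5
Reactants: 8
Product: 11 (1S,3R,5S)-3-{[(4-methoxyphenyl)methoxy]methyl}-1,5-dimethyl-2,6,7-trioxabicyclo[3.2.1]octane, via hydroperoxy ketone 9 (not isolated), via dioxolanol 10 (not isolated)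
Conditions: Mn(acac)3 (5 mol %), O2 (1 atm), THF, rt; then CSA (10 mol %), 4 Å MS, CH2Cl2, 0 °C to rt; chromatography to remove the C5 epimer
Reagents that add atoms: dioxygen, O=O
Why: Mn(III) exchanges onto the cyclopropanol oxygen, the C1–C2 bond undergoes β-scission toward the tertiary carbon, the β-keto radical captures O2, and the peroxyl radical is reduced and protonated to hydroperoxy ketone 9; in effect O–O is inserted into a cyclopropane bond, and all ring diastereomers of 8 funnel through the same radical. The closest known reaction is the Mn-catalysed aerobic oxidation of cyclopropanols to 1,2-dioxolan-3-ols, here followed by the acid-catalysed exchange of a peroxyhemiketal OH for an alkoxy group. The dioxolane closes by 5-exo-trig addition of OOH to the ketone (10); the temporary oxane closes by 6-exo-trig attack of the side-chain hydroxyl on the 1,2-dioxolan-3-ylium ion formed with CSA, which is only possible cis across the dioxolane and so fixes C1 of 11 relative to C5. Oxygen capture at the planar radical is not face-selective, so C5 should arise in both configurations in comparable amounts; because the carbinol centre from 2 is in place the two ketals are diastereomers (CH2OPMB exo in 11, endo in its epimer), and isolating 11 is what fixes the C3 configuration of the target. The step needs regioselective ring cleavage, secured by tertiary over primary radical stability, and chemoselectivity for the cyclopropanol over the secondary alcohol and the PMB ether, secured by the strain-driven fragmentation under neutral conditions.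

Step 6
Reactants: 11; 12 allyltrimethylsilane
Product: 13 (2R)-1-[(3S,5S)-3,5-dimethyl-5-(prop-2-en-1-yl)-1,2-dioxolan-3-yl]-3-[(4-methoxyphenyl)methoxy]propan-2-ol
Conditions: TiCl4 (1.1 equiv), CH2Cl2, −78 °C; aq. NaHCO3
Reagents that add atoms: none
Why: Hosomi–Sakurai-type allylation of a peroxyketal (Lewis acid substitution of a 3-alkoxy-1,2-dioxolane via the 1,2-dioxolan-3-ylium ion): TiCl4 should bind the more basic ketal ether oxygen, the C1–O2 bond ionises while the titanium alkoxide arm still covers the face it leaves, and allyl is delivered to the opposite face, i.e. with inversion at the former ketal carbon, which sets C5 with allyl trans to the C3 arm.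

Step 7
Reactants: 13
Product: 14 (2R)-3-[(3S,5S)-3,5-dimethyl-5-(prop-2-en-1-yl)-1,2-dioxolan-3-yl]propane-1,2-diol
Conditions: DDQ, CH2Cl2/pH 7 buffer, 0 °C to rt
Reagents that add atoms: none
Why: Oxidative PMB ether cleavage by DDQ (hydride abstraction at the electron-rich benzylic position, then hydrolysis) should free the primary alcohol without touching the di-tert-alkyl peroxide, the terminal alkene or the stereocentres.

Step 8
Reactants: 14
Product: 16 [(3R,5S)-3,5-dimethyl-5-(prop-2-en-1-yl)-1,2-dioxolan-3-yl]acetic acid, via aldehyde 15 (not isolated)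
Conditions: NaIO4, THF/H2O, 0 °C; extractive work-up; then NaClO2, NaH2PO4, 2-methylbut-2-ene, t-BuOH/H2O, 0 °C
Reagents that add atoms: sodium chlorite, [Na+].[O-]Cl=O
Why: Malaprade glycol cleavage removes the auxiliary carbinol carbon as formaldehyde, and the β-peroxy aldehyde is oxidised at once under buffered, mildly acidic Pinnick conditions so that β-elimination of the peroxide is avoided; no ring stereocentre is affected.

Step 9
Reactants: 16
Product: 17 methyl [(3R,5S)-3,5-dimethyl-5-(prop-2-en-1-yl)-1,2-dioxolan-3-yl]acetate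
Conditions: TMSCHN2, toluene/MeOH, 0 °C
Reagents that add atoms: (trimethylsilyl)diazomethane, C[Si](C)(C)C=[N+]=[N-]
Why: Esterification with (trimethylsilyl)diazomethane in methanol avoids base, to which the β-peroxy carbonyl system is sensitive.

Step 10
Reactants: 17; 18 hex-5-en-1-ol
Product: 19 methyl [(3R,5S)-5-(7-hydroxyhept-2-en-1-yl)-3,5-dimethyl-1,2-dioxolan-3-yl]acetate (E/Z mixture)
Conditions: Grubbs II (5 mol %), 18 (3 equiv), CH2Cl2, 40 °C
Reagents that add atoms: none
Why: Olefin cross-metathesis of the unhindered allyl group with an excess of the terminal alkene partner should give the internal alkene, whose geometry is immaterial because it is saturated next; di-tert-alkyl peroxides are expected to tolerate the Ru alkylidene.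

Step 11
Reactants: 19
Product: 20 methyl [(3R,5S)-5-(7-hydroxyheptyl)-3,5-dimethyl-1,2-dioxolan-3-yl]acetate
Conditions: KO2C–N=N–CO2K, AcOH, MeOH, 0 °C to rt
Reagents that add atoms: none
Why: Diimide reduction (concerted syn transfer of H2 from HN=NH) saturates the C=C bond and, unlike catalytic hydrogenation, leaves the O–O bond intact.

Step 12
Reactants: 20
Product: 21 methyl [(3R,5S)-3,5-dimethyl-5-(7-oxoheptyl)-1,2-dioxolan-3-yl]acetate
Conditions: Dess–Martin periodinane, NaHCO3, CH2Cl2, rt
Reagents that add atoms: none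
Why: Dess–Martin oxidation should stop at the aldehyde under buffered, non-basic conditions that spare the peroxide and the ester.

Step 13
Reactants: 21; 22 (triphenylphosphoranylidene)acetaldehyde
Product: 23 methyl {(3R,5S)-3,5-dimethyl-5-[(7E)-9-oxonon-7-en-1-yl]-1,2-dioxolan-3-yl}acetate
Conditions: toluene, 70 °C
Reagents that add atoms: none
Why: Wittig reaction with the stabilised formylmethylene ylide should give the (E)-enal (E selectivity typical of stabilised ylides) and so sets the 7E double bond under neutral conditions.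

Step 14
Reactants: 24 (3Z)-hex-3-en-1-ol; 25 1-phenyl-1H-tetrazole-5-thiol
Product: 26 5-{[(3Z)-hex-3-en-1-yl]sulfanyl}-1-phenyl-1H-tetrazole
Conditions: PPh3, DIAD, THF, 0 °C to rt
Reagents that add atoms: none
Why: Mitsunobu thioetherification (SN2 displacement of the alkoxyphosphonium ion by the acidic thiol) leaves the Z alkene untouched.

Step 15
Reactants: 26
Product: 27 5-{[(3Z)-hex-3-en-1-yl]sulfonyl}-1-phenyl-1H-tetrazole
Conditions: (NH4)6Mo7O24·4H2O (10 mol %), 30 % H2O2, EtOH, 0 °C to rt
Reagents that add atoms: hydrogen peroxide, OO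
Why: Molybdate-catalysed peroxide oxidation of the sulfide to the sulfone is selective for sulfur over the isolated Z alkene.

Step 16
Reactants: 23; 27
Product: 28 methyl {(3R,5S)-3,5-dimethyl-5-[(7E,9E,12Z)-pentadeca-7,9,12-trien-1-yl]-1,2-dioxolan-3-yl}acetate
Conditions: 27 (1.3 equiv), KHMDS (1.2 equiv), DME, −78 °C, 30 min; then 23, −78 to −20 °C
Reagents that add atoms: none
Why: Julia–Kocienski olefination: the potassium α-sulfonyl carbanion adds to the enal, and Smiles rearrangement with loss of SO2 and the tetrazolate should give the new 9E double bond (E selectivity favoured by K+/DME); the sulfone is premetalated so that the ester α-protons do not meet free base, and the 7E and 12Z bonds and both ring stereocentres are untouched.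

**Compound list**
1 | ethyl 2-methyl-3-oxobutanoate | CCOC(=O)C(C)C(C)=O | starting material
2 | (2R)-2-{[(4-methoxyphenyl)methoxy]methyl}oxirane | COc1ccc(COC[C@H]2CO2)cc1 | starting material
3 | (5R)-3-acetyl-5-{[(4-methoxyphenyl)methoxy]methyl}-3-methyloxolan-2-one (C3 epimers) | CC(=O)C1(C)C[C@H](COCc2ccc(OC)cc2)OC1=O | intermediate
4 | (4R)-2-acetyl-4-hydroxy-5-[(4-methoxyphenyl)methoxy]-2-methylpentanoic acid (C2 epimers) | CC(=O)C(C)(C[C@@H](O)COCc1ccc(OC)cc1)C(=O)O | intermediate
5 | (5R)-5-hydroxy-6-[(4-methoxyphenyl)methoxy]-3-methylhexan-2-one (C3 epimers) | CC(=O)C(C)C[C@@H](O)COCc1ccc(OC)cc1 | intermediate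
6 | {[(5R)-6-[(4-methoxyphenyl)methoxy]-3-methyl-5-[(trimethylsilyl)oxy]hex-2-en-2-yl]oxy}(trimethyl)silane (E/Z) | CC(O[Si](C)(C)C)=C(C)C[C@@H](O[Si](C)(C)C)COCc1ccc(OC)cc1 | intermediate
7 | bis(trimethylsilyl) ether of 8 (ring diastereomers) | CC1(O[Si](C)(C)C)CC1(C)C[C@@H](O[Si](C)(C)C)COCc2ccc(OC)cc2 | intermediate
8 | 2-{(2R)-2-hydroxy-3-[(4-methoxyphenyl)methoxy]propyl}-1,2-dimethylcyclopropan-1-ol (ring diastereomers) | CC1(O)CC1(C)C[C@@H](O)COCc2ccc(OC)cc2 | intermediate
9 | (6R)-4-hydroperoxy-6-hydroxy-7-[(4-methoxyphenyl)methoxy]-4-methylheptan-2-one (C4 epimers) | CC(=O)CC(C)(OO)C[C@@H](O)COCc1ccc(OC)cc1 | intermediate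
10 | 5-{(2R)-2-hydroxy-3-[(4-methoxyphenyl)methoxy]propyl}-3,5-dimethyl-1,2-dioxolan-3-ol (ring epimers) | CC1(O)CC(C)(C[C@@H](O)COCc2ccc(OC)cc2)OO1 | intermediate
11 | (1S,3R,5S)-3-{[(4-methoxyphenyl)methoxy]methyl}-1,5-dimethyl-2,6,7-trioxabicyclo[3.2.1]octane | C[C@@]12C[C@](C)(C[C@H](COCc3ccc(OC)cc3)O2)OO1 | intermediate
12 | allyltrimethylsilane | C=CC[Si](C)(C)C | starting material
13 | (2R)-1-[(3S,5S)-3,5-dimethyl-5-(prop-2-en-1-yl)-1,2-dioxolan-3-yl]-3-[(4-methoxyphenyl)methoxy]propan-2-ol | C=CC[C@@]1(C)C[C@](C)(C[C@@H](O)COCc2ccc(OC)cc2)OO1 | intermediate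
14 | (2R)-3-[(3S,5S)-3,5-dimethyl-5-(prop-2-en-1-yl)-1,2-dioxolan-3-yl]propane-1,2-diol | C=CC[C@@]1(C)C[C@](C)(C[C@@H](O)CO)OO1 | intermediate
15 | [(3R,5S)-3,5-dimethyl-5-(prop-2-en-1-yl)-1,2-dioxolan-3-yl]acetaldehyde | C=CC[C@@]1(C)C[C@](C)(CC=O)OO1 | intermediate
16 | [(3R,5S)-3,5-dimethyl-5-(prop-2-en-1-yl)-1,2-dioxolan-3-yl]acetic acid | C=CC[C@@]1(C)C[C@](C)(CC(=O)O)OO1 | intermediate
17 | methyl [(3R,5S)-3,5-dimethyl-5-(prop-2-en-1-yl)-1,2-dioxolan-3-yl]acetate | C=CC[C@@]1(C)C[C@](C)(CC(=O)OC)OO1 | intermediate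
18 | hex-5-en-1-ol | C=CCCCCO | starting material
19 | methyl [(3R,5S)-5-(7-hydroxyhept-2-en-1-yl)-3,5-dimethyl-1,2-dioxolan-3-yl]acetate (E/Z) | OCCCCC=CC[C@@]1(C)C[C@](C)(CC(=O)OC)OO1 | intermediate
20 | methyl [(3R,5S)-5-(7-hydroxyheptyl)-3,5-dimethyl-1,2-dioxolan-3-yl]acetate | OCCCCCCC[C@@]1(C)C[C@](C)(CC(=O)OC)OO1 | intermediate
21 | methyl [(3R,5S)-3,5-dimethyl-5-(7-oxoheptyl)-1,2-dioxolan-3-yl]acetate | O=CCCCCCC[C@@]1(C)C[C@](C)(CC(=O)OC)OO1 | intermediate
22 | (triphenylphosphoranylidene)acetaldehyde | O=CC=P(c1ccccc1)(c1ccccc1)c1ccccc1 | starting material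
23 | methyl {(3R,5S)-3,5-dimethyl-5-[(7E)-9-oxonon-7-en-1-yl]-1,2-dioxolan-3-yl}acetate | O=C/C=C/CCCCCC[C@@]1(C)C[C@](C)(CC(=O)OC)OO1 | intermediate
24 | (3Z)-hex-3-en-1-ol | CC/C=C\CCO | starting material
25 | 1-phenyl-1H-tetrazole-5-thiol | Sc1nnnn1-c1ccccc1 | starting material
26 | 5-{[(3Z)-hex-3-en-1-yl]sulfanyl}-1-phenyl-1H-tetrazole | CC/C=C\CCSc1nnnn1-c1ccccc1 | intermediate
27 | 5-{[(3Z)-hex-3-en-1-yl]sulfonyl}-1-phenyl-1H-tetrazole | CC/C=C\CCS(=O)(=O)c1nnnn1-c1ccccc1 | intermediate
28 | methyl {(3R,5S)-3,5-dimethyl-5-[(7E,9E,12Z)-pentadeca-7,9,12-trien-1-yl]-1,2-dioxolan-3-yl}acetate | CC/C=C\C/C=C/C=C/CCCCCC[C@@]1(C)C[C@](C)(CC(=O)OC)OO1 | target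

**Step count**
Total: 16 steps. Longest linear sequence: 14 steps (steps 1–13 and 16, from 1 and 2).

**Steps most likely to fail**

1. Step 5. Oxygen capture by the planar tertiary radical has no facial bias, so at best about half of the material can have the needed configuration at the peroxide carbon and the rest is lost on separation. In addition, the hydroperoxy ketone may suffer metal-induced O–O cleavage or collapse to an epoxy ketone before ketalisation. Fallback, leaving the radical manifold and setting out from 2: copper-catalysed opening with isopropenylmagnesium bromide should give (2R)-1-[(4-methoxyphenyl)methoxy]-4-methylpent-4-en-2-ol F1. Epoxidation (mCPBA, NaHCO3) gives (2R)-1-[(4-methoxyphenyl)methoxy]-3-(2-methyloxiran-2-yl)propan-2-ol F2, of which both epoxide epimers serve. Excess 2-lithio-2-methyl-1,3-dithiane opens the epoxide at CH2 to (2R)-1-[(4-methoxyphenyl)methoxy]-4-methyl-5-(2-methyl-1,3-dithian-2-yl)pentane-2,4-diol F3, and MeI/CaCO3 in aqueous MeCN frees (6R)-4,6-dihydroxy-7-[(4-methoxyphenyl)methoxy]-4-methylheptan-2-one F4. Ethereal H2O2 with catalytic acid (the classical conversion of tertiary β-hydroxy ketones into 1,2-dioxolan-3-ols), then CSA, rejoins the route at 11. In this variant the C–OO bond forms by capture of a planar tertiary cation inside the ring that becomes the oxane, so the carbinol centre can bias closure toward the exo ketal.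

2. Step 6. If the peroxycarbenium ion outlives the ion pair, the allylsilane can attack from both faces and the trans relationship erodes; the Lewis acid may also remove the PMB group early or trigger heterolysis of the O–O bond. Fallback, from 11 with a different control element: MeOH/CSA should open the bridge to (2R)-1-[(3S)-5-methoxy-3,5-dimethyl-1,2-dioxolan-3-yl]-3-[(4-methoxyphenyl)methoxy]propan-2-ol F5. The carbinol is capped (TBDPSCl, imidazole) as tert-butyl{[(2R)-1-[(3S)-5-methoxy-3,5-dimethyl-1,2-dioxolan-3-yl]-3-[(4-methoxyphenyl)methoxy]propan-2-yl]oxy}diphenylsilane F6. Allylation of this monocyclic peroxyketal (allyltrimethylsilane, SnCl4, −78 °C) then runs under steric control by the bulky silyloxy arm to tert-butyl{[(2R)-1-[(3S,5S)-3,5-dimethyl-5-(prop-2-en-1-yl)-1,2-dioxolan-3-yl]-3-[(4-methoxyphenyl)methoxy]propan-2-yl]oxy}diphenylsilane F7. TBAF/AcOH returns to the route at 13.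

3. Step 16. The new double bond may form with insufficient E selectivity, and any free base can deprotonate α to the ester and open the dioxolane by retro-oxa-Michael elimination. Fallback, from 24 and 23: 24 is converted (I2, PPh3, imidazole) into (3Z)-1-iodohex-3-ene F8 and then (PPh3, MeCN, reflux) into [(3Z)-hex-3-en-1-yl](triphenyl)phosphonium iodide F9. The salt-free ylide (NaHMDS, THF, −78 °C) reacts with 23 in a Z-selective Wittig reaction to give methyl {(3R,5S)-3,5-dimethyl-5-[(7E,9Z,12Z)-pentadeca-7,9,12-trien-1-yl]-1,2-dioxolan-3-yl}acetate F10. Catalytic iodine in daylight then isomerises only the conjugated 9Z bond to 9E, leaving the isolated 12Z bond alone, and arrives at 28.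

**Further compounds**
F1 | step 5 | (2R)-1-[(4-methoxyphenyl)methoxy]-4-methylpent-4-en-2-ol | C=C(C)C[C@@H](O)COCc1ccc(OC)cc1
F2 | step 5 | (2R)-1-[(4-methoxyphenyl)methoxy]-3-(2-methyloxiran-2-yl)propan-2-ol (epoxide epimers) | CC1(CO1)C[C@@H](O)COCc2ccc(OC)cc2
F3 | step 5 | (2R)-1-[(4-methoxyphenyl)methoxy]-4-methyl-5-(2-methyl-1,3-dithian-2-yl)pentane-2,4-diol (C4 epimers) | CC1(CC(C)(O)C[C@@H](O)COCc2ccc(OC)cc2)SCCCS1
F4 | step 5 | (6R)-4,6-dihydroxy-7-[(4-methoxyphenyl)methoxy]-4-methylheptan-2-one (C4 epimers) | CC(=O)CC(C)(O)C[C@@H](O)COCc1ccc(OC)cc1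
F5 | step 6 | (2R)-1-[(3S)-5-methoxy-3,5-dimethyl-1,2-dioxolan-3-yl]-3-[(4-methoxyphenyl)methoxy]propan-2-ol (C5 epimers) | COC1(C)C[C@](C)(C[C@@H](O)COCc2ccc(OC)cc2)OO1
F6 | step 6 | tert-butyl{[(2R)-1-[(3S)-5-methoxy-3,5-dimethyl-1,2-dioxolan-3-yl]-3-[(4-methoxyphenyl)methoxy]propan-2-yl]oxy}diphenylsilane (C5 epimers) | COC1(C)C[C@](C)(C[C@@H](O[Si](c2ccccc2)(c2ccccc2)C(C)(C)C)COCc2ccc(OC)cc2)OO1
F7 | step 6 | tert-butyl{[(2R)-1-[(3S,5S)-3,5-dimethyl-5-(prop-2-en-1-yl)-1,2-dioxolan-3-yl]-3-[(4-methoxyphenyl)methoxy]propan-2-yl]oxy}diphenylsilane | C=CC[C@@]1(C)C[C@](C)(C[C@@H](O[Si](c2ccccc2)(c2ccccc2)C(C)(C)C)COCc2ccc(OC)cc2)OO1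
F8 | step 16 | (3Z)-1-iodohex-3-ene | CC/C=C\CCI
F9 | step 16 | [(3Z)-hex-3-en-1-yl](triphenyl)phosphonium iodide | CC/C=C\CC[P+](c1ccccc1)(c1ccccc1)c1ccccc1.[I-]
F10 | step 16 | methyl {(3R,5S)-3,5-dimethyl-5-[(7E,9Z,12Z)-pentadeca-7,9,12-trien-1-yl]-1,2-dioxolan-3-yl}acetate | CC/C=C\C/C=C\C=C\CCCCCC[C@@]1(C)C[C@](C)(CC(=O)OC)OO1
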